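Cuts, in retrosynthetic order:
- the four O–Si bonds;
- C3–C4 of ring C together with C2–H, which opens the flavanone to an O-(1-arylvinyl)salicylaldehyde;
- C2=CH2, back to an aryl ester whose O1–C2 bond joins a ring A phenol to a ring B acid;
- the formyl carbon–ring A bond (aryl iodide);
- the geranyl–ring B bond (aryl bromide plus geranylstannane).

Enabling feature: in ring C, C2 carries both O1 and ring B, C3 is a bare CH2, and the C4 carbonyl sits on ring A ortho to O1. Ring C is therefore the formal adduct of a ring A formyl C–H bond across a 1,1-disubstituted enol ether C2=C3 that has no allylic hydrogen.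
Forward order: the ring B acid (silylation, Stille geranylation, Pinnick oxidation) and the ring A iodophenol (iodination, bis-silylation) are made separately. They are joined as an ester, methylenated and formylated; ring C closes last by an atom-economic isomerization, and fluoride frees the four phenols.
Stereochemistry: C2, the only stereocenter, is created in the ring closure by hydride delivery from rhodium bearing a chiral bisphosphine. The E alkene is bought with geranyl chloride.
A carbanion at C3 would expel the ring A phenoxide by β-elimination; hydroacylation avoids any such intermediate.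

Key step: step 10

Assumption: the route is written for the enantiomer of DTBM-SEGPHOS that exposes the Re face of the enol ether carbon. A test run shows which of the two equally available enantiomers this is.
Abbreviations: TBS = tert-butyldimethylsilyl; geranyl = (2E)-3,7-dimethylocta-2,6-dien-1-yl.

Step 1
Reactants: 1 3-bromo-4,5-dihydroxybenzaldehyde
Product: 2 3-bromo-4,5-bis(TBS-oxy)benzaldehyde
Conditions: TBSCl (2.4 equiv), imidazole (5 equiv), DMF, 0 °C to rt
Reagents that add atoms: tert-butyldimethylsilyl chloride CC(C)(C)[Si](C)(C)Cl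
Why: Imidazole-promoted silylation of both catechol hydroxyls gives fluoride-labile ethers that tolerate every later step and can be removed at the end without acid, base or hydrogen, none of which the geranyl chain and C2 would bear.

Step 2
Reactants: 3 geranyl chloride
Product: 4 tributyl(geranyl)stannane
Conditions: Bu3SnH, LiN(iPr)2, THF, −78 to 0 °C; then 3, −78 °C to rt
Reagents that add atoms: tributyltin hydride CCCC[SnH](CCCC)CCCC
Why: SN2 displacement of the primary allylic chloride by the soft stannyl anion occurs at the unhindered terminus at low temperature and keeps the E geometry of the purchased chloride.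

Step 3
Reactants: 2 3-bromo-4,5-bis(TBS-oxy)benzaldehyde; 4 tributyl(geranyl)stannane
Product: 5 3-geranyl-4,5-bis(TBS-oxy)benzaldehyde
Conditions: Pd(PPh3)4 (5 mol %), toluene, 100 °C, argon
Reagents that add atoms: none
Why: Stille coupling of an aryl bromide with an allylic stannane runs under neutral conditions that spare the aldehyde and the silyl ethers, and reductive elimination at the less hindered primary terminus of the geranylpalladium intermediate should give the linear E product.

Step 4
Reactants: 5 3-geranyl-4,5-bis(TBS-oxy)benzaldehyde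
Product: 6 3-geranyl-4,5-bis(TBS-oxy)benzoic acid
Conditions: NaClO2, NaH2PO4, 2-methyl-2-butene (large excess), t-BuOH/THF/H2O, 0 °C to rt
Reagents that add atoms: sodium chlorite [Na+].[O-]Cl=O
Why: Pinnick oxidation converts the aldehyde into the acid in a weakly acidic buffer that leaves aryl silyl ethers intact, and the excess 2-methyl-2-butene takes up the hypochlorous acid before it reaches the geranyl alkenes.

Step 5
Reactants: 7 phloroglucinol (benzene-1,3,5-triol)
Product: 8 2-iodobenzene-1,3,5-triol
Conditions: I2 (1.0 equiv), NaHCO3, THF/H2O, 0 °C, used at once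
Reagents that add atoms: iodine II
Why: Electrophilic aromatic iodination of the threefold-symmetric triol can give only one monoiodide, so the site of the future formyl carbon between two oxygens is fixed by symmetry.

Step 6
Reactants: 8 2-iodobenzene-1,3,5-triol
Product: 9 2-iodo-3,5-bis(TBS-oxy)phenol
Conditions: TBSCl (2.0 equiv), imidazole (4 equiv), DMF, −10 to 0 °C
Reagents that add atoms: tert-butyldimethylsilyl chloride CC(C)(C)[Si](C)(C)Cl
Why: Silylation under steric control should take the hydroxyl para to iodine first and then one of the two equivalent hydroxyls beside iodine, leaving one free phenol (future O1) next to the iodide, while mono- and trisilylated material is separated and recycled.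

Step 7
Reactants: 6 3-geranyl-4,5-bis(TBS-oxy)benzoic acid; 9 2-iodo-3,5-bis(TBS-oxy)phenol
Product: 10 2-iodo-3,5-bis(TBS-oxy)phenyl 3-geranyl-4,5-bis(TBS-oxy)benzoate
Conditions: DCC (1.1 equiv), DMAP (cat.), CH2Cl2, 0 °C to rt
Reagents that add atoms: none
Why: Steglich esterification joins the two halves through the future O1–C2 bond under neutral conditions, and DMAP acyl transfer copes with the ortho-iodophenol.

Step 8
Reactants: 10 2-iodo-3,5-bis(TBS-oxy)phenyl 3-geranyl-4,5-bis(TBS-oxy)benzoate
Product: 11 1-{1-[2-iodo-3,5-bis(TBS-oxy)phenoxy]ethenyl}-3-geranyl-4,5-bis(TBS-oxy)benzene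
Conditions: Cp2TiMe2 (2.5 equiv), toluene, 70 °C, dark; hexane, filtration through basic alumina
Reagents that add atoms: dimethyltitanocene C[Ti+2]C.c1cc[cH-]c1.c1cc[cH-]c1
Why: In the Petasis methylenation, thermolysis of Cp2TiMe2 gives Cp2Ti=CH2, which converts aryl benzoates into aryl 1-arylvinyl ethers through an oxatitanacyclobutane, and the reagent is neither acidic nor basic, so silyl ethers, aryl iodide and trisubstituted alkenes are left alone.

Step 9
Reactants: 11 1-{1-[2-iodo-3,5-bis(TBS-oxy)phenoxy]ethenyl}-3-geranyl-4,5-bis(TBS-oxy)benzene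
Product: 13 2-{1-[3-geranyl-4,5-bis(TBS-oxy)phenyl]ethenyloxy}-4,6-bis(TBS-oxy)benzaldehyde, via arylmagnesium chloride 12 (not isolated)
Conditions: iPrMgCl·LiCl (1.2 equiv), THF, −20 to 0 °C; DMF (3 equiv), 0 °C; pH 7 aqueous quench; Et3N-deactivated silica
Reagents that add atoms: N,N-dimethylformamide CN(C)C=O; isopropylmagnesium chloride–lithium chloride CC(C)[Mg]Cl.[Li+].[Cl-] (magnesium and chlorine of 12 only)
Why: Iodine–magnesium exchange is fast for an iodide flanked by two oxygen substituents, the arylmagnesium species does not undergo the oxygen-to-carbon silyl shift that an aryllithium would risk, and Bouveault-type formylation with a neutral quench delivers the aldehyde without hydrolysing the enol ether.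

Step 10
Reactants: 13 2-{1-[3-geranyl-4,5-bis(TBS-oxy)phenyl]ethenyloxy}-4,6-bis(TBS-oxy)benzaldehyde
Product: 14 (2S)-5,7-bis(TBS-oxy)-2-[3-geranyl-4,5-bis(TBS-oxy)phenyl]chroman-4-one
Conditions: [Rh(cod)Cl]2 (2.5 mol %), DTBM-SEGPHOS (5 mol %, enantiomer that gives the (2S) ketone), NaB[3,5-(CF3)2C6H3]4 (5 mol %), dry 1,4-dioxane, 60–80 °C, argon
Reagents that add atoms: none
Why: Proposed new method: the cationic monovalent rhodium bisphosphine complex should insert into the formyl C–H bond of 13, bind the tethered 1,1-disubstituted enol ether, deliver hydride to the oxygen- and aryl-bearing carbon (future C2) and release ring C by acyl–alkyl reductive elimination from a seven-membered trivalent rhodacycle, which forms the C3–C4 bond. The closest known reaction type is the enantioselective intramolecular alkene hydroacylation of ortho-allylbenzaldehydes to 3-substituted tetralones and of N-(1-substituted vinyl)indole-2-carbaldehydes to cyclic β-amino ketones with the same catalyst family, whereas an O-(1-arylvinyl)salicylaldehyde has not been shown. Ring C closes in a formal 6-endo-trig mode, both alkene carbons ending in the ring. The only new stereocenter, C2, is set in the hydride transfer, the pocket of the twofold-symmetric ligand exposing the Re face of the alkene carbon to Rh–H, which gives (S). The step needs hydride at C2 and acyl at CH2 rather than the reverse addition to a 2-methyl-2-arylbenzofuran-3-one, and the 1,1-disubstitution secures this because the reverse insertion demands a tertiary alkylrhodium and a reductive elimination to a quaternary carbon. The enol ether has no allylic hydrogen, so alkene isomerization cannot occur, the C2–O1 bond lies inside the rhodacycle and cannot align for β-aryloxide elimination, and the trisubstituted geranyl alkenes bind too weakly to compete.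

Step 11
Reactants: 14 (2S)-5,7-bis(TBS-oxy)-2-[3-geranyl-4,5-bis(TBS-oxy)phenyl]chroman-4-one
Product: 15 isonymphaeol B, (2S)-2-(3-geranyl-4,5-dihydroxyphenyl)-5,7-dihydroxychroman-4-one
Conditions: Et3N·3HF (excess), THF, 0 °C to rt, argon; pH 5–6 aqueous work-up
Reagents that add atoms: none
Why: Fluoride cleavage of the four aryl silyl ethers with the weakly acidic amine–HF complex avoids free phenoxide, so both the ring opening to the chalcone that would racemize C2 and the acid-induced cyclization of the geranyl chain onto the neighbouring phenol should be suppressed.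

Compound list
1 | 3-bromo-4,5-dihydroxybenzaldehyde | O=Cc1cc(O)c(O)c(Br)c1 | starting material
2 | 3-bromo-4,5-bis(TBS-oxy)benzaldehyde | O=Cc1cc(O[Si](C)(C)C(C)(C)C)c(O[Si](C)(C)C(C)(C)C)c(Br)c1 | intermediate
3 | geranyl chloride | CC(C)=CCC/C(C)=C/CCl | starting material
4 | tributyl(geranyl)stannane | CC(C)=CCC/C(C)=C/C[Sn](CCCC)(CCCC)CCCC | intermediate
5 | 3-geranyl-4,5-bis(TBS-oxy)benzaldehyde | CC(C)=CCC/C(C)=C/Cc1cc(C=O)cc(O[Si](C)(C)C(C)(C)C)c1O[Si](C)(C)C(C)(C)C | intermediate
6 | 3-geranyl-4,5-bis(TBS-oxy)benzoic acid | CC(C)=CCC/C(C)=C/Cc1cc(C(=O)O)cc(O[Si](C)(C)C(C)(C)C)c1O[Si](C)(C)C(C)(C)C | intermediate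
7 | phloroglucinol | Oc1cc(O)cc(O)c1 | starting material
8 | 2-iodobenzene-1,3,5-triol | Oc1cc(O)c(I)c(O)c1 | intermediate
9 | 2-iodo-3,5-bis(TBS-oxy)phenol | Oc1cc(O[Si](C)(C)C(C)(C)C)cc(O[Si](C)(C)C(C)(C)C)c1I | intermediate
10 | 2-iodo-3,5-bis(TBS-oxy)phenyl 3-geranyl-4,5-bis(TBS-oxy)benzoate | CC(C)=CCC/C(C)=C/Cc1cc(C(=O)Oc2cc(O[Si](C)(C)C(C)(C)C)cc(O[Si](C)(C)C(C)(C)C)c2I)cc(O[Si](C)(C)C(C)(C)C)c1O[Si](C)(C)C(C)(C)C | intermediate
11 | 1-{1-[2-iodo-3,5-bis(TBS-oxy)phenoxy]ethenyl}-3-geranyl-4,5-bis(TBS-oxy)benzene | CC(C)=CCC/C(C)=C/Cc1cc(C(=C)Oc2cc(O[Si](C)(C)C(C)(C)C)cc(O[Si](C)(C)C(C)(C)C)c2I)cc(O[Si](C)(C)C(C)(C)C)c1O[Si](C)(C)C(C)(C)C | intermediate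
12 | arylmagnesium chloride from 11 (not isolated) | CC(C)=CCC/C(C)=C/Cc1cc(C(=C)Oc2cc(O[Si](C)(C)C(C)(C)C)cc(O[Si](C)(C)C(C)(C)C)c2[Mg]Cl)cc(O[Si](C)(C)C(C)(C)C)c1O[Si](C)(C)C(C)(C)C | intermediate
13 | 2-{1-[3-geranyl-4,5-bis(TBS-oxy)phenyl]ethenyloxy}-4,6-bis(TBS-oxy)benzaldehyde | CC(C)=CCC/C(C)=C/Cc1cc(C(=C)Oc2cc(O[Si](C)(C)C(C)(C)C)cc(O[Si](C)(C)C(C)(C)C)c2C=O)cc(O[Si](C)(C)C(C)(C)C)c1O[Si](C)(C)C(C)(C)C | intermediate
14 | (2S)-5,7-bis(TBS-oxy)-2-[3-geranyl-4,5-bis(TBS-oxy)phenyl]chroman-4-one | CC(C)=CCC/C(C)=C/Cc1cc([C@@H]2CC(=O)c3c(O[Si](C)(C)C(C)(C)C)cc(O[Si](C)(C)C(C)(C)C)cc3O2)cc(O[Si](C)(C)C(C)(C)C)c1O[Si](C)(C)C(C)(C)C | intermediate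
15 | isonymphaeol B | CC(C)=CCC/C(C)=C/Cc1cc([C@@H]2CC(=O)c3c(O)cc(O)cc3O2)cc(O)c1O | target

Total step count: 11. Longest linear sequence: 8 (steps 1, 3, 4, 7, 8, 9, 10, 11).

Steps most likely to fail

Step 10. The catalyst may be lost through decarbonylation of the doubly ortho-substituted aldehyde. Alkene insertion may be slow or run with reversed regiochemistry, and facial selectivity may be poor. The fallback closes ring C at the O1–C2 bond instead and separates the enantiomers by kinetic resolution. It sets out from aldehyde 5 and comes back at 14.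
- Commercial 2,4,6-trihydroxyacetophenone is bis-silylated (TBSCl, 2 equiv, imidazole, DMF). The chelated hydroxyl stays free, giving 1-[2-hydroxy-4,6-bis(TBS-oxy)phenyl]ethanone F1.
- Its dilithio derivative (LiN(SiMe3)2, 2.2 equiv, THF, −78 °C) adds to 5 to give the racemic aldol 3-hydroxy-1-[2-hydroxy-4,6-bis(TBS-oxy)phenyl]-3-[3-geranyl-4,5-bis(TBS-oxy)phenyl]propan-1-one F2.
- An intramolecular Mitsunobu reaction (PPh3, DIAD, toluene, 0 °C) gives the racemic tetrasilyl flavanone F3.
- Asymmetric transfer hydrogenation follows (Cp*RhCl[(R,R)-TsDPEN], HCO2H/Et3N, EtOAc, rt), a kinetic resolution known for prenylated flavanones and stopped near half conversion. It should reduce the (2R)-ketone to the cis-(2R,4R)-flavan-4-ol F4 and leave 14, which is separated by chromatography.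

Step 3. Regiochemical and geometric integrity may be lost in the allyl transfer through σ–π–σ interconversion of the geranylpalladium intermediate, and oxidative addition may be slow next to the bulky silyl ether. The fallback reverses the polarity: the arene becomes the nucleophile and geranyl bromide the SN2 electrophile. It sets out from 2 and comes back at 5.
- Aldehyde 2 is masked (HC(OMe)3, PPTS cat., MeOH) as 3-bromo-4,5-bis(TBS-oxy)benzaldehyde dimethyl acetal F5.
- Magnesium insertion (Mg turnings, LiCl, THF, 0 °C to rt) gives the arylmagnesium bromide F6.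
- Copper-catalysed alkylation (Li2CuCl4, 5 mol %, commercial geranyl bromide, −20 °C) gives 3-geranyl-4,5-bis(TBS-oxy)benzaldehyde dimethyl acetal F7.
- Mild hydrolysis (PPTS, acetone/H2O) returns 5.

Step 6. Over- and under-silylation may occur, and the air- and light-sensitive iodotriol may decay before it is protected. The fallback desymmetrizes first and halogenates afterwards. It sets out from 7 and comes back at 9.
- Phloroglucinol is bis-silylated (TBSCl, 2 equiv, imidazole, DMF) to 3,5-bis(TBS-oxy)phenol F8.
- F8 is monoiodinated (NIS, 1.0 equiv, CH2Cl2, −20 °C). The position between the two silyl ethers is shielded, so iodine should enter next to the free hydroxyl.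

Further compounds
F1 | step 10 | 1-[2-hydroxy-4,6-bis(TBS-oxy)phenyl]ethanone | CC(=O)c1c(O)cc(O[Si](C)(C)C(C)(C)C)cc1O[Si](C)(C)C(C)(C)C
F2 | step 10 | racemic 3-hydroxy-1-[2-hydroxy-4,6-bis(TBS-oxy)phenyl]-3-[3-geranyl-4,5-bis(TBS-oxy)phenyl]propan-1-one | CC(C)=CCC/C(C)=C/Cc1cc(C(O)CC(=O)c2c(O)cc(O[Si](C)(C)C(C)(C)C)cc2O[Si](C)(C)C(C)(C)C)cc(O[Si](C)(C)C(C)(C)C)c1O[Si](C)(C)C(C)(C)C
F3 | step 10 | racemic 5,7-bis(TBS-oxy)-2-[3-geranyl-4,5-bis(TBS-oxy)phenyl]chroman-4-one | CC(C)=CCC/C(C)=C/Cc1cc(C2CC(=O)c3c(O[Si](C)(C)C(C)(C)C)cc(O[Si](C)(C)C(C)(C)C)cc3O2)cc(O[Si](C)(C)C(C)(C)C)c1O[Si](C)(C)C(C)(C)C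
F4 | step 10 | (2R,4R)-5,7-bis(TBS-oxy)-2-[3-geranyl-4,5-bis(TBS-oxy)phenyl]chroman-4-ol | CC(C)=CCC/C(C)=C/Cc1cc([C@H]2C[C@@H](O)c3c(O[Si](C)(C)C(C)(C)C)cc(O[Si](C)(C)C(C)(C)C)cc3O2)cc(O[Si](C)(C)C(C)(C)C)c1O[Si](C)(C)C(C)(C)C
F5 | step 3 | 3-bromo-4,5-bis(TBS-oxy)benzaldehyde dimethyl acetal | COC(OC)c1cc(O[Si](C)(C)C(C)(C)C)c(O[Si](C)(C)C(C)(C)C)c(Br)c1
F6 | step 3 | arylmagnesium bromide from F5 | COC(OC)c1cc(O[Si](C)(C)C(C)(C)C)c(O[Si](C)(C)C(C)(C)C)c([Mg]Br)c1
F7 | step 3 | 3-geranyl-4,5-bis(TBS-oxy)benzaldehyde dimethyl acetal | CC(C)=CCC/C(C)=C/Cc1cc(C(OC)OC)cc(O[Si](C)(C)C(C)(C)C)c1O[Si](C)(C)C(C)(C)C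
F8 | step 6 | 3,5-bis(TBS-oxy)phenol | Oc1cc(O[Si](C)(C)C(C)(C)C)cc(O[Si](C)(C)C(C)(C)C)c1
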